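**Retrosynthetic overview**
- Last bond: C7–C8 (alkene CH to the CH(CH3) on the central pyranone), made by an enantioconvergent nickel-catalysed reductive coupling of a west alkenyl bromide with an east 1-chloroethyl pyranone, all three esters already in place.
- East fragment (key step): symmetric 2,6-diethyl-3,5-dimethyl-4-pyranone is dearomatised by O-silylation and deprotonation to its silyl trienol ether and desymmetrised by an enantioselective anti vinylogous Mukaiyama aldol with propanal; the second ethyl arm is then chlorinated and the carbinol acetylated in one pot.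
- West fragment: a second molecule of the same pyranone is desymmetrised by an anti, Felkin-selective vinylogous aldol of its lithium dienolate with an aldehyde made by an Evans anti-aldol of (E)-3-bromo-2-methylacrolein.
- No ring is constructed: both 4-pyranone rings come intact from the symmetric pyranone (central ring introduced in step 1, terminal ring in step 6).

Assumption: 2,6-diethyl-3,5-dimethyl-4H-pyran-4-one and (S)-4-benzyl-3-propanoyl-1,3-thiazolidine-2-thione are bought as catalogue compounds; minor diastereomers are removed by chromatography where they arise.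

**Step 1**
Reactants: 1 2,6-diethyl-3,5-dimethyl-4H-pyran-4-one; 2 propanal
Product: 6 2-ethyl-6-[(2S,3S)-3-hydroxypentan-2-yl]-3,5-dimethyl-4H-pyran-4-one, via 4-silyloxypyrylium triflate 3 (not isolated), via silyl trienol ether 4 (not isolated), via O-silyl aldol adduct 5 (not isolated)
Conditions: Me3SiOSO2CF3 (1.05 equiv), Et3N (1.2 equiv), CH2Cl2, −78 → 0 °C; evaporate, pentane extraction, switch to EtCN; 2, (S)-4-(1H-indol-3-ylmethyl)-2-phenyl-3-tosyl-1,3,2-oxazaborolidin-5-one (1.0 equiv), −78 °C; then 1 M HCl, THF, 0 °C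
Reagents that add atoms: none
Why: Proposed new method: O-silylation of the basic pyranone carbonyl gives 4-silyloxypyrylium 3, whose ethyl CH2 is deprotonated by Et3N (anhydrobase formation) to the dearomatised silyl trienol ether 4, a vinylogous silyl enolate whose exocyclic carbon attacks the boron-bound aldehyde through an open antiperiplanar transition state (anti C-2/C-3) and re-aromatises to a 4-silyloxypyrylium that hands its silyl group to the aldolate, while the indole of the (S)-tryptophan-derived promoter shields the aldehyde Si face so that Re attack sets 3S and, with anti selection, 2S; the closest known chemistry is the silyl triflate/amine soft enolisation of ketones, the oxazaborolidinone-promoted vinylogous Mukaiyama aldol of silyl dienolates with aliphatic aldehydes and the anti-selective lithium dienolate aldol of this pyranone class.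

**Step 2**
Reactants: 6 2-ethyl-6-[(2S,3S)-3-hydroxypentan-2-yl]-3,5-dimethyl-4H-pyran-4-one
Product: 9 (2S,3S)-2-[6-(1-chloroethyl)-3,5-dimethyl-4-oxo-4H-pyran-2-yl]pentan-3-yl acetate (both epimers at the C–Cl carbon), via dilithium alkoxide dienolate 7 (not isolated), via lithium chloro alkoxide 8 (not isolated)
Conditions: LiN(SiMe3)2 (2.2 equiv), THF, −78 °C; cannulated into C2Cl6 (1.5 equiv), THF, −78 °C; then Ac2O (4 equiv), −78 → 0 °C
Reagents that add atoms: hexachloroethane ClC(Cl)(Cl)C(Cl)(Cl)Cl; acetic anhydride CC(=O)OC(C)=O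
Why: After alkoxide formation the only readily removable proton is on the remaining ethyl CH2, and the resulting vinylogous enolate is chlorinated at its exocyclic carbon (electrophilic enolate halogenation, re-aromatising) before the lithium alkoxide is O-acetylated; the new C–Cl centre is uncontrolled on purpose because step 8 is stereoconvergent.

**Step 3**
Reactants: 10 2-methylprop-2-enal (methacrolein)
Product: 12 (E)-3-bromo-2-methylprop-2-enal, via dibromide 11 (not isolated)
Conditions: Br2, CH2Cl2, −78 → 0 °C; then Et3N, 0 → 23 °C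
Reagents that add atoms: bromine BrBr
Why: Alkene bromination followed by E2 dehydrobromination gives the conjugated bromo-enal, the thermodynamically preferred E isomer (Br trans to CHO) fixing the later alkene geometry.

**Step 4**
Reactants: 12 (E)-3-bromo-2-methylprop-2-enal; 13 (S)-4-benzyl-3-propanoyl-1,3-thiazolidine-2-thione
Product: 14 (S)-4-benzyl-3-[(2S,3R,4E)-5-bromo-2,4-dimethyl-3-(trimethylsilyloxy)pent-4-enoyl]-1,3-thiazolidine-2-thione
Conditions: MgBr2·OEt2 (20 mol%), Et3N (2 equiv), Me3SiCl (1.5 equiv), EtOAc, 23 °C; pH 7 work-up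
Reagents that add atoms: chlorotrimethylsilane C[Si](C)(C)Cl
Why: Evans magnesium-halide-catalysed direct anti-aldol (soft enolisation, silylation of the magnesium aldolate turns the catalyst over), which works with non-enolisable α-substituted enals; the (S)-thiazolidinethione directs the anti adduct with 2S,3R configuration.

**Step 5**
Reactants: 14 (S)-4-benzyl-3-[(2S,3R,4E)-5-bromo-2,4-dimethyl-3-(trimethylsilyloxy)pent-4-enoyl]-1,3-thiazolidine-2-thione
Product: 15 (2S,3R,4E)-5-bromo-2,4-dimethyl-3-(trimethylsilyloxy)pent-4-enal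
Conditions: i-Bu2AlH (1.5 equiv), CH2Cl2, −78 °C; aq. KNaC4H4O6
Reagents that add atoms: none
Why: N-acyl thiazolidinethiones are reduced at −78 °C to a stable tetrahedral aluminium hemiaminal that releases the aldehyde only on work-up (direct auxiliary-to-aldehyde reduction), leaving the alkenyl bromide, the silyl ether and the α-stereocentre untouched.

**Step 6**
Reactants: 1 2,6-diethyl-3,5-dimethyl-4H-pyran-4-one; 15 (2S,3R,4E)-5-bromo-2,4-dimethyl-3-(trimethylsilyloxy)pent-4-enal
Product: 18 2-[(2R,3R,4R,5R,6E)-7-bromo-3,5-dihydroxy-4,6-dimethylhept-6-en-2-yl]-6-ethyl-3,5-dimethyl-4H-pyran-4-one, via lithium dienolate 16 (not isolated), via lithium aldolate 17 (not isolated)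
Conditions: 1 (1.3 equiv), LiN(SiMe3)2 (1.25 equiv), THF, −78 °C; 15, −78 °C; then 1 M HCl, THF, 0 °C
Reagents that add atoms: none
Why: Vinylogous aldol of the pyranone lithium dienolate, whose open transition state gives the anti C-2/C-3 relationship, while Felkin–Anh attack on the α-methyl aldehyde (reinforced by the anti β-silyloxy group) sets C-3 syn to the C-4 methyl and anti to the C-5 oxygen; the acid quench removes the trimethylsilyl group.

**Step 7**
Reactants: 18 2-[(2R,3R,4R,5R,6E)-7-bromo-3,5-dihydroxy-4,6-dimethylhept-6-en-2-yl]-6-ethyl-3,5-dimethyl-4H-pyran-4-one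
Product: 19 (2R,3R,4R,5R,6E)-7-bromo-2-(6-ethyl-3,5-dimethyl-4-oxo-4H-pyran-2-yl)-4,6-dimethylhept-6-ene-3,5-diyl dipropanoate
Conditions: (EtCO)2O (6 equiv), pyridine, 4-(dimethylamino)pyridine (0.3 equiv), CH2Cl2, 23 °C
Reagents that add atoms: propanoic anhydride CCC(=O)OC(=O)CC
Why: Nucleophile-catalysed acylation of both secondary alcohols under weakly basic conditions that do not trigger β-elimination; no stereocentre is touched.

**Step 8**
Reactants: 19 (2R,3R,4R,5R,6E)-7-bromo-2-(6-ethyl-3,5-dimethyl-4-oxo-4H-pyran-2-yl)-4,6-dimethylhept-6-ene-3,5-diyl dipropanoate; 9 (2S,3S)-2-[6-(1-chloroethyl)-3,5-dimethyl-4-oxo-4H-pyran-2-yl]pentan-3-yl acetate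
Product: 20 (2R,3R,4R,5R,6E,8S)-8-{6-[(2S,3S)-3-acetoxypentan-2-yl]-3,5-dimethyl-4-oxo-4H-pyran-2-yl}-2-(6-ethyl-3,5-dimethyl-4-oxo-4H-pyran-2-yl)-4,6-dimethylnon-6-ene-3,5-diyl dipropanoate (CNP0295731.1)
Conditions: 9 (1.5 equiv), NiCl2(MeOCH2CH2OMe) (10 mol%), (3aR,3a'R,8aS,8a'S)-2,2'-(cyclopropane-1,1-diyl)bis(3a,8a-dihydro-8H-indeno[1,2-d]oxazole) (11 mol%), Mn powder (3 equiv), NaI (0.5 equiv), N,N-dimethylacetamide, 0 °C
Reagents that add atoms: none
Why: Proposed new method: iodide exchange and halogen abstraction turn either epimer of 9 into the same planar pyranonyl-stabilised secondary radical, which is captured by the chiral bis(oxazoline) alkenylnickel species formed from 19 and reductively eliminated under ligand control to set 8S with retention of the E alkene, without base so the acidic C-8–H and the three esters survive; the closest known reaction is the nickel-catalysed enantioconvergent reductive cross-coupling of 1-arylethyl chlorides with alkenyl bromides using Mn as terminal reductant.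

**Compound list**
1 | 2,6-diethyl-3,5-dimethyl-4H-pyran-4-one | CCc1oc(CC)c(C)c(=O)c1C | starting material
2 | propanal | CCC=O | starting material
3 | 2,6-diethyl-3,5-dimethyl-4-(trimethylsilyloxy)pyrylium trifluoromethanesulfonate (not isolated) | CCc1[o+]c(CC)c(C)c(O[Si](C)(C)C)c1C.[O-]S(=O)(=O)C(F)(F)F | intermediate
4 | 6-ethyl-2-ethylidene-3,5-dimethyl-4-(trimethylsilyloxy)-2H-pyran (not isolated) | C[Si](C)(C)OC1=C(C)C(=CC)OC(CC)=C1C | intermediate
5 | 2-ethyl-3,5-dimethyl-6-[(2S,3S)-3-(trimethylsilyloxy)pentan-2-yl]-4H-pyran-4-one (not isolated) | CCc1oc([C@@H](C)[C@H](CC)O[Si](C)(C)C)c(C)c(=O)c1C | intermediate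
6 | 2-ethyl-6-[(2S,3S)-3-hydroxypentan-2-yl]-3,5-dimethyl-4H-pyran-4-one | CCc1oc([C@@H](C)[C@H](CC)O)c(C)c(=O)c1C | intermediate
7 | dilithium (2S,3S)-2-(6-ethylidene-3,5-dimethyl-4-oxido-6H-pyran-2-yl)pentan-3-olate (not isolated) | [Li+].[Li+].[O-]C1=C(C)C(=CC)OC([C@@H](C)[C@H](CC)[O-])=C1C | intermediate
8 | lithium (2S,3S)-2-[6-(1-chloroethyl)-3,5-dimethyl-4-oxo-4H-pyran-2-yl]pentan-3-olate (not isolated) | [Li+].CC(Cl)c1oc([C@@H](C)[C@H](CC)[O-])c(C)c(=O)c1C | intermediate
9 | (2S,3S)-2-[6-(1-chloroethyl)-3,5-dimethyl-4-oxo-4H-pyran-2-yl]pentan-3-yl acetate (epimer mixture at C–Cl) | CC(Cl)c1oc([C@@H](C)[C@H](CC)OC(C)=O)c(C)c(=O)c1C | intermediate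
10 | 2-methylprop-2-enal | CC(=C)C=O | starting material
11 | 2,3-dibromo-2-methylpropanal (racemic, not isolated) | CC(Br)(CBr)C=O | intermediate
12 | (E)-3-bromo-2-methylprop-2-enal | O=C/C(C)=C/Br | intermediate
13 | (S)-4-benzyl-3-propanoyl-1,3-thiazolidine-2-thione | CCC(=O)N1[C@@H](Cc2ccccc2)CSC1=S | starting material
14 | (S)-4-benzyl-3-[(2S,3R,4E)-5-bromo-2,4-dimethyl-3-(trimethylsilyloxy)pent-4-enoyl]-1,3-thiazolidine-2-thione | S=C1SC[C@H](Cc2ccccc2)N1C(=O)[C@@H](C)[C@@H](O[Si](C)(C)C)/C(C)=C/Br | intermediate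
15 | (2S,3R,4E)-5-bromo-2,4-dimethyl-3-(trimethylsilyloxy)pent-4-enal | O=C[C@@H](C)[C@@H](O[Si](C)(C)C)/C(C)=C/Br | intermediate
16 | lithium 6-ethyl-2-ethylidene-3,5-dimethyl-2H-pyran-4-olate (not isolated) | [Li+].[O-]C1=C(C)C(=CC)OC(CC)=C1C | intermediate
17 | lithium (2R,3R,4R,5R,6E)-7-bromo-2-(6-ethyl-3,5-dimethyl-4-oxo-4H-pyran-2-yl)-4,6-dimethyl-5-(trimethylsilyloxy)hept-6-en-3-olate (not isolated) | [Li+].[O-][C@H]([C@@H](C)[C@@H](O[Si](C)(C)C)/C(C)=C/Br)[C@@H](C)c1oc(CC)c(C)c(=O)c1C | intermediate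
18 | 2-[(2R,3R,4R,5R,6E)-7-bromo-3,5-dihydroxy-4,6-dimethylhept-6-en-2-yl]-6-ethyl-3,5-dimethyl-4H-pyran-4-one | O[C@H]([C@@H](C)[C@@H](O)/C(C)=C/Br)[C@@H](C)c1oc(CC)c(C)c(=O)c1C | intermediate
19 | (2R,3R,4R,5R,6E)-7-bromo-2-(6-ethyl-3,5-dimethyl-4-oxo-4H-pyran-2-yl)-4,6-dimethylhept-6-ene-3,5-diyl dipropanoate | CCC(=O)O[C@H]([C@@H](C)[C@@H](OC(=O)CC)/C(C)=C/Br)[C@@H](C)c1oc(CC)c(C)c(=O)c1C | intermediate
20 | (2R,3R,4R,5R,6E,8S)-8-{6-[(2S,3S)-3-acetoxypentan-2-yl]-3,5-dimethyl-4-oxo-4H-pyran-2-yl}-2-(6-ethyl-3,5-dimethyl-4-oxo-4H-pyran-2-yl)-4,6-dimethylnon-6-ene-3,5-diyl dipropanoate | CCC(=O)O[C@H]([C@@H](C)[C@@H](OC(=O)CC)/C(C)=C/[C@H](C)c1oc([C@@H](C)[C@H](CC)OC(C)=O)c(C)c(=O)c1C)[C@@H](C)c1oc(CC)c(C)c(=O)c1C | target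

**Totals and risks**
Total step count: 8. Longest linear sequence: 6 (steps 3, 4, 5, 6, 7, 8); the east fragment takes 2 steps (1, 2).

Steps most likely to fail:

Step 1 (anti selectivity and enantioselectivity of the new Mukaiyama variant; the facial sense of the promoter is assigned by model and must be checked, the mirror-image promoter being equally accessible). The fallback sets out from 1 and 2 and comes back at 6. Compound 1 is deprotonated to lithium dienolate 16 (LiN(SiMe3)2, THF, −78 °C, as in step 6) and treated directly with 2, giving by the substrate-controlled anti-selective vinylogous aldol the racemic anti lithium aldolate F1, which aqueous NH4Cl converts into the racemic anti alcohol F2. Kinetic resolution with immobilised lipase from Burkholderia cepacia and vinyl acetate (t-BuOMe, 30 °C, about 55% conversion) acetylates the faster-reacting 3R carbinol to the (2R,3R)-acetate F3 and leaves 6, which is separated by chromatography.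

Step 8 (hindered pyranonyl chloride and a trisubstituted alkenyl bromide in a fragment union; ligand control at C-8 unproven for this substrate class). The fallback sets out from 9 and comes back at 20. Zn dust and LiCl in THF at 25 °C convert 9 into the configurationally labile pyranonylethylzinc chloride F4, a zinc vinylogous enolate that tolerates the esters. F4 is coupled with 19 in a dynamic kinetic asymmetric Negishi reaction catalysed by dichloro{(R)-N,N-dimethyl-1-[(S)-2-(diphenylphosphino)ferrocenyl]ethylamine}palladium (5 mol%, THF, 0 °C), the ligand antipode being chosen by assay to deliver 8S.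

Step 6 (Felkin versus anti-Felkin ratio of a lithium dienolate addition may be modest). The fallback sets out from 1 and 15 and comes back at 18. Compound 1 is converted through 3 into silyl trienol ether 4 as in step 1, and 4 is added to 15 with the mirror-image promoter, (R)-4-(1H-indol-3-ylmethyl)-2-phenyl-3-tosyl-1,3,2-oxazaborolidin-5-one (EtCN, −78 °C). This reagent-controlled Si-face Mukaiyama aldol is matched with the Felkin and 1,3-anti bias of the aldehyde and gives the bis(trimethylsilyl) ether F5, which 1 M HCl in THF at 0 °C cleaves to 18.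

**Further compounds**
F1 | step 1 | racemic lithium (2S*,3S*)-2-(6-ethyl-3,5-dimethyl-4-oxo-4H-pyran-2-yl)pentan-3-olate | [Li+].CCc1oc([C@@H](C)[C@H](CC)[O-])c(C)c(=O)c1C.[Li+].CCc1oc([C@H](C)[C@@H](CC)[O-])c(C)c(=O)c1C
F2 | step 1 | racemic 2-ethyl-6-[(2S*,3S*)-3-hydroxypentan-2-yl]-3,5-dimethyl-4H-pyran-4-one | CCc1oc([C@@H](C)[C@H](CC)O)c(C)c(=O)c1C.CCc1oc([C@H](C)[C@@H](CC)O)c(C)c(=O)c1C
F3 | step 1 | (2R,3R)-2-(6-ethyl-3,5-dimethyl-4-oxo-4H-pyran-2-yl)pentan-3-yl acetate | CCc1oc([C@H](C)[C@@H](CC)OC(C)=O)c(C)c(=O)c1C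
F4 | step 8 | chloro{1-[6-((2S,3S)-3-acetoxypentan-2-yl)-3,5-dimethyl-4-oxo-4H-pyran-2-yl]ethyl}zinc | CC([Zn]Cl)c1oc([C@@H](C)[C@H](CC)OC(C)=O)c(C)c(=O)c1C
F5 | step 6 | 2-[(2R,3R,4R,5R,6E)-7-bromo-4,6-dimethyl-3,5-bis(trimethylsilyloxy)hept-6-en-2-yl]-6-ethyl-3,5-dimethyl-4H-pyran-4-one | C[Si](C)(C)O[C@H]([C@@H](C)[C@@H](O[Si](C)(C)C)/C(C)=C/Br)[C@@H](C)c1oc(CC)c(C)c(=O)c1C
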